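**Plan**

1. Retrosynthesis: the three O-allyl caps (O5, O7, O4′) come off last; ring C is then cut at C3–C4 and at O1–C8a together, leaving a ring A amide (C4 acyl, fluorine on C8a, prenyl on C6 between O5 and O7) and a ring B carbinol whose O1 and C3 are both nucleophilic.
2. What makes this possible: in ring A, C8a is ortho to the C4 carbonyl and meta to both ring oxygens (C5, C7), so a C8a–F bond becomes an SNAr site the moment C4 is a ketone; O1 and C3 sit 1,3 on C2, so a β-oxido alkyllithium can deliver both bonds.
3. Forward, ring A piece: 5-fluororesorcinol bis-MOM ether is lithiated twice (prenyl between the oxygens, then the Weinreb amide next to fluorine), and MOM is exchanged for allyl.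
4. Forward, ring B piece: 4-bromophenol is ortho-prenylated, O-allylated, epoxidised (Shi), acylated to the α-chloro ketone, reduced (CBS) and converted to the iodohydrin.
5. Ring C is the only ring made in the route: one flask joins the two pieces by C-acylation (C3–C4) and then O-arylation (O1–C8a); palladium-catalysed deallylation gives the target.
6. Stereochemistry: the oxirane centre (R) comes from reagent control in the Shi epoxidation; C2 (S) comes from catalyst control in the CBS reduction and passes through the key step with none of its bonds touched; 6- versus 8-prenyl is fixed because only C8a bears a leaving group.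

Key step: step 12

Remark: lithiation of the bis-MOM ether 3 between its two OMOM groups, and the R sense of the Shi epoxidation with the D-fructose-derived ketone, are assumed from the behaviour of close analogues (the antipodal ketone would be used if the sense were opposite); prenyl = 3-methylbut-2-en-1-yl, allyl = prop-2-en-1-yl.

**Route**

Step 1
Reactants: 1 5-fluorobenzene-1,3-diol; 2 chloromethyl methyl ether
Product: 3 1-fluoro-3,5-bis(methoxymethoxy)benzene
Conditions: i-Pr2NEt, CH2Cl2, 0 °C → rt
Reagents that add atoms: chloromethyl methyl ether (2), COCCl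
Why: Williamson-type O-alkylation of both phenols gives the base-stable bis-acetal, whose OMOM groups direct the two lithiations that follow.

Step 2
Reactants: 3 1-fluoro-3,5-bis(methoxymethoxy)benzene; 4 prenyl bromide
Product: 6 5-fluoro-1,3-bis(methoxymethoxy)-2-prenylbenzene, via aryllithium 5 (not isolated)
Conditions: n-BuLi, THF, 0 °C; then 4, −78 °C → rt
Reagents that add atoms: prenyl bromide (4), CC(C)=CCBr
Why: Directed ortho-metalation should take the C–H chelated by both OMOM groups (this aryllithium is not ortho to fluorine, so no aryne can form), and SN2 alkylation at the primary carbon of prenyl bromide places the prenyl group between the two oxygens.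

Step 3
Reactants: 6 5-fluoro-1,3-bis(methoxymethoxy)-2-prenylbenzene; 7 N-methoxy-N-methylcarbamoyl chloride
Product: 9 6-fluoro-N-methoxy-2,4-bis(methoxymethoxy)-N-methyl-3-prenylbenzamide, via aryllithium 8 (not isolated)
Conditions: s-BuLi, TMEDA, THF, −78 °C; then 7, −78 °C
Reagents that add atoms: N-methoxy-N-methylcarbamoyl chloride (7), CON(C)C(=O)Cl
Why: A second directed ortho-metalation at the ring C–H flanked by F and OMOM (held at −78 °C so that LiF is not lost to an aryne), followed by acyl substitution on the carbamoyl chloride, should give the Weinreb amide directly.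

Step 4
Reactants: 9 6-fluoro-N-methoxy-2,4-bis(methoxymethoxy)-N-methyl-3-prenylbenzamide
Product: 10 6-fluoro-2,4-dihydroxy-N-methoxy-N-methyl-3-prenylbenzamide
Conditions: 3 M HCl (aq), MeOH, 40 °C
Reagents that add atoms: none
Why: Acid-catalysed acetal methanolysis should free both phenols without touching the prenyl alkene or the amide, and is done here because the last deprotection of the route must be non-acidic.

Step 5
Reactants: 10 6-fluoro-2,4-dihydroxy-N-methoxy-N-methyl-3-prenylbenzamide; 11 allyl bromide
Product: 12 2,4-bis(allyloxy)-6-fluoro-N-methoxy-N-methyl-3-prenylbenzamide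
Conditions: K2CO3, DMF, 40 °C
Reagents that add atoms: allyl bromide (11), C=CCBr
Why: Williamson etherification of both phenoxides installs allyl ethers, which withstand organolithiums and alkoxides and leave later under neutral palladium catalysis.

Step 6
Reactants: 13 4-bromophenol; 4 prenyl bromide
Product: 14 4-bromo-2-prenylphenol
Conditions: NaH, toluene, 0 °C → rt
Reagents that add atoms: prenyl bromide (4), CC(C)=CCBr
Why: ortho-C-alkylation of a sodium phenoxide held as a tight ion pair in a non-polar solvent (para position blocked by bromine) is the classical route to 2-prenylphenols.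

Step 7
Reactants: 14 4-bromo-2-prenylphenol; 11 allyl bromide
Product: 15 1-(allyloxy)-4-bromo-2-prenylbenzene
Conditions: K2CO3, acetone, reflux
Reagents that add atoms: allyl bromide (11), C=CCBr
Why: Williamson etherification caps the phenol so that it cannot open the oxirane made in the next step.

Step 8
Reactants: 15 1-(allyloxy)-4-bromo-2-prenylbenzene; 16 potassium peroxymonosulfate
Product: 17 (3R)-3-[2-(allyloxy)-5-bromobenzyl]-2,2-dimethyloxirane
Conditions: D-fructose-derived Shi ketone (30 mol %), Oxone (2KHSO5·KHSO4·K2SO4), K2CO3, Bu4NHSO4, Na2B4O7/Na2EDTA buffer, MeCN/CH2(OMe)2, 0 °C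
Reagents that add atoms: potassium peroxymonosulfate (16), [K+].[O-]S(=O)(=O)OO
Why: In this Shi asymmetric epoxidation the chiral dioxirane should attack the electron-rich trisubstituted alkene far faster than the monosubstituted allyl alkene, and its spiro transition state should set the R oxirane centre (reagent control).

Step 9
Reactants: 17 (3R)-3-[2-(allyloxy)-5-bromobenzyl]-2,2-dimethyloxirane; 18 2-chloro-N-methoxy-N-methylacetamide
Product: 21 2-chloro-1-{4-(allyloxy)-3-[((2R)-3,3-dimethyloxiran-2-yl)methyl]phenyl}ethan-1-one, via aryllithium 19 (not isolated), via lithium hemiaminal 20 (not isolated)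
Conditions: n-BuLi, THF, −78 °C; then 18, −78 °C; aq. NH4Cl
Reagents that add atoms: 2-chloro-N-methoxy-N-methylacetamide (18), CON(C)C(=O)CCl
Why: Bromine–lithium exchange at −78 °C should outrun attack on the hindered oxirane or the allyl ether, and the chelated Weinreb adduct stops the acylation at the α-chloro ketone.

Step 10
Reactants: 21 2-chloro-1-{4-(allyloxy)-3-[((2R)-3,3-dimethyloxiran-2-yl)methyl]phenyl}ethan-1-one
Product: 23 (1R)-2-chloro-1-{4-(allyloxy)-3-[((2R)-3,3-dimethyloxiran-2-yl)methyl]phenyl}ethan-1-ol, via borate ester 22 (not isolated)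
Conditions: (R)-2-methyl-CBS-oxazaborolidine (20 mol %), catecholborane, toluene, −78 °C; then MeOH, pH 7 buffer
Reagents that add atoms: none
Why: In this Corey–Bakshi–Shibata reduction the catalyst delivers hydride to one carbonyl face with the aryl group as the large substituent, which should give the R chlorohydrin (catalyst control), while catecholborane at −78 °C spares the alkenes and the oxirane.

Step 11
Reactants: 23 (1R)-2-chloro-1-{4-(allyloxy)-3-[((2R)-3,3-dimethyloxiran-2-yl)methyl]phenyl}ethan-1-ol; 24 sodium iodide
Product: 25 (1R)-2-iodo-1-{4-(allyloxy)-3-[((2R)-3,3-dimethyloxiran-2-yl)methyl]phenyl}ethan-1-ol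
Conditions: NaI, NaHCO3 (trace), butanone, 70 °C, dark
Reagents that add atoms: sodium iodide (24), [Na+].[I-]
Why: Finkelstein exchange (SN2 at the primary carbon, driven by precipitation of NaCl) leaves the carbinol centre untouched, and the hindered trisubstituted oxirane should resist iodide under neutral conditions.

Step 12
Reactants: 25 (1R)-2-iodo-1-{4-(allyloxy)-3-[((2R)-3,3-dimethyloxiran-2-yl)methyl]phenyl}ethan-1-ol; 12 2,4-bis(allyloxy)-6-fluoro-N-methoxy-N-methyl-3-prenylbenzamide
Product: 29 (2S)-5,7-bis(allyloxy)-2-{4-(allyloxy)-3-[((2R)-3,3-dimethyloxiran-2-yl)methyl]phenyl}-6-prenylchroman-4-one, via dilithio species 26 (not isolated), via lithium hemiaminal 27 (not isolated), via lithium aldolate 28 (not isolated)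
Conditions: n-BuLi (1 equiv) then t-BuLi (2.1 equiv), Et2O, −78 °C; 12 (1.1 equiv) in THF, −78 °C; AcOH (1 equiv), DMPU, −78 → 0 °C
Reagents that add atoms: none
Why: Proposed new method: O-deprotonation and iodine–lithium exchange of 25 should give the β-oxido alkyllithium 26 (persistent at −78 °C because Li2O is a poor leaving group), whose carbon adds to the Weinreb amide 12 and stops at the chelated adduct 27 (bond C3–C4), after which one equivalent of AcOH releases the ketone as its lithium alkoxide 28, whose oxygen attacks the C8a–F carbon just made ortho-activated by the new C4 ketone and expels LiF through a Meisenheimer complex (bond O1–C8a). The closest known reaction types are the ketone synthesis from organolithiums and Weinreb amides, the acylation of β-oxido organolithiums, and the intramolecular SNAr closure of 2-fluoroaryl β-hydroxy ketones to chroman-4-ones, but their merger in one flask as a [3+3] annulation has not been shown. Ring C closes in a 6-endo-trig sense with respect to the C4a=C8a π bond, as an oxa-Michael addition–elimination on the vinylogous acyl fluoride C4(=O)–C4a=C8a–F. No new stereocentre is formed: C2 is carried in from (R)-25 with its four bonds untouched and becomes 2S only because C3 now ranks below the aryl group, and the oxirane centre is a spectator. The step needs single acylation (secured by the stable Weinreb chelate), carbonyl attack in preference to fluoride displacement or C8–H deprotonation (secured by −78 °C), ring closure faster than retro-aldol cleavage or E1cB loss of the C2 oxygen (secured by intramolecular six-ring attack on a C–F bond ortho to the ketone, the lithium counter-ion and a temperature at or below 0 °C), and one ring A regiochemistry (secured because only C8a carries fluorine while O5 is capped).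

Step 13
Reactants: 29 (2S)-5,7-bis(allyloxy)-2-{4-(allyloxy)-3-[((2R)-3,3-dimethyloxiran-2-yl)methyl]phenyl}-6-prenylchroman-4-one
Product: 30 (2S)-5,7-dihydroxy-2-{4-hydroxy-3-[((2R)-3,3-dimethyloxiran-2-yl)methyl]phenyl}-6-prenylchroman-4-one
Conditions: Pd(PPh3)4 (zerovalent palladium, 10 mol %), morpholine, THF, rt, degassed
Reagents that add atoms: none
Why: In this Tsuji–Trost-type deallylation zerovalent palladium ionises the three aryl allyl ethers to π-allyl complexes that morpholine captures, under near-neutral conditions that should leave the oxirane, the prenyl group and the C2 centre untouched.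

**Compound list**

1 | 5-fluorobenzene-1,3-diol (5-fluororesorcinol) | Oc1cc(O)cc(F)c1 | starting material
2 | chloromethyl methyl ether | COCCl | starting material
3 | 1-fluoro-3,5-bis(methoxymethoxy)benzene | COCOc1cc(F)cc(OCOC)c1 | intermediate
4 | 1-bromo-3-methylbut-2-ene (prenyl bromide) | CC(C)=CCBr | starting material
5 | [4-fluoro-2,6-bis(methoxymethoxy)phenyl]lithium (formed in the flask) | [Li]c1c(OCOC)cc(F)cc1OCOC | intermediate
6 | 5-fluoro-1,3-bis(methoxymethoxy)-2-prenylbenzene | COCOc1cc(F)cc(OCOC)c1CC=C(C)C | intermediate
7 | N-methoxy-N-methylcarbamoyl chloride | CON(C)C(=O)Cl | starting material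
8 | [6-fluoro-2,4-bis(methoxymethoxy)-3-prenylphenyl]lithium (formed in the flask) | [Li]c1c(F)cc(OCOC)c(CC=C(C)C)c1OCOC | intermediate
9 | 6-fluoro-N-methoxy-2,4-bis(methoxymethoxy)-N-methyl-3-prenylbenzamide | CON(C)C(=O)c1c(F)cc(OCOC)c(CC=C(C)C)c1OCOC | intermediate
10 | 6-fluoro-2,4-dihydroxy-N-methoxy-N-methyl-3-prenylbenzamide | CON(C)C(=O)c1c(F)cc(O)c(CC=C(C)C)c1O | intermediate
11 | 3-bromoprop-1-ene (allyl bromide) | C=CCBr | starting material
12 | 2,4-bis(allyloxy)-6-fluoro-N-methoxy-N-methyl-3-prenylbenzamide | CON(C)C(=O)c1c(F)cc(OCC=C)c(CC=C(C)C)c1OCC=C | intermediate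
13 | 4-bromophenol | Oc1ccc(Br)cc1 | starting material
14 | 4-bromo-2-prenylphenol | CC(C)=CCc1cc(Br)ccc1O | intermediate
15 | 1-(allyloxy)-4-bromo-2-prenylbenzene | CC(C)=CCc1cc(Br)ccc1OCC=C | intermediate
16 | potassium peroxymonosulfate (KHSO5, active salt of Oxone) | [K+].[O-]S(=O)(=O)OO | starting material
17 | (3R)-3-[2-(allyloxy)-5-bromobenzyl]-2,2-dimethyloxirane | C=CCOc1ccc(Br)cc1C[C@H]1OC1(C)C | intermediate
18 | 2-chloro-N-methoxy-N-methylacetamide | CON(C)C(=O)CCl | starting material
19 | {4-(allyloxy)-3-[((2R)-3,3-dimethyloxiran-2-yl)methyl]phenyl}lithium (formed in the flask) | [Li]c1ccc(OCC=C)c(C[C@H]2OC2(C)C)c1 | intermediate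
20 | lithium hemiaminal from 19 and 18 (formed in the flask; new carbon centre undefined) | CON(C)C(CCl)(O[Li])c1ccc(OCC=C)c(C[C@H]2OC2(C)C)c1 | intermediate
21 | 2-chloro-1-{4-(allyloxy)-3-[((2R)-3,3-dimethyloxiran-2-yl)methyl]phenyl}ethan-1-one | O=C(CCl)c1ccc(OCC=C)c(C[C@H]2OC2(C)C)c1 | intermediate
22 | catechol borate ester of chlorohydrin 23 (formed in the flask) | ClC[C@H](OB1Oc2ccccc2O1)c1ccc(OCC=C)c(C[C@H]2OC2(C)C)c1 | intermediate
23 | (1R)-2-chloro-1-{4-(allyloxy)-3-[((2R)-3,3-dimethyloxiran-2-yl)methyl]phenyl}ethan-1-ol | ClC[C@@H](c1ccc(OCC=C)c(C[C@H]2OC2(C)C)c1)O | intermediate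
24 | sodium iodide | [Na+].[I-] | starting material
25 | (1R)-2-iodo-1-{4-(allyloxy)-3-[((2R)-3,3-dimethyloxiran-2-yl)methyl]phenyl}ethan-1-ol | IC[C@@H](c1ccc(OCC=C)c(C[C@H]2OC2(C)C)c1)O | intermediate
26 | dilithio species of 25: lithium 2-lithio-1-arylethan-1-olate with the carbinol configuration of 25 retained (formed in the flask) | [Li]C[C@@H](c1ccc(OCC=C)c(C[C@H]2OC2(C)C)c1)O[Li] | intermediate
27 | dilithium hemiaminal from 26 and 12 (formed in the flask; hemiaminal carbon undefined) | CON(C)C(O[Li])(C[C@@H](c1ccc(OCC=C)c(C[C@H]2OC2(C)C)c1)O[Li])c1c(F)cc(OCC=C)c(CC=C(C)C)c1OCC=C | intermediate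
28 | lithium alkoxide of the β-hydroxy ketone 1-[2,4-bis(allyloxy)-6-fluoro-3-prenylphenyl]-3-aryl-3-hydroxypropan-1-one (formed in the flask) | O=C(C[C@@H](c1ccc(OCC=C)c(C[C@H]2OC2(C)C)c1)O[Li])c1c(F)cc(OCC=C)c(CC=C(C)C)c1OCC=C | intermediate
29 | (2S)-5,7-bis(allyloxy)-2-{4-(allyloxy)-3-[((2R)-3,3-dimethyloxiran-2-yl)methyl]phenyl}-6-prenylchroman-4-one | CC(C)=CCc1c(OCC=C)cc2c(c1OCC=C)C(=O)C[C@@H](c1ccc(OCC=C)c(C[C@H]3OC3(C)C)c1)O2 | intermediate
30 | (2S)-5,7-dihydroxy-2-{4-hydroxy-3-[((2R)-3,3-dimethyloxiran-2-yl)methyl]phenyl}-6-prenylchroman-4-one | CC(C)=CCc1c(O)cc2c(c1O)C(=O)C[C@@H](c1ccc(O)c(C[C@H]3OC3(C)C)c1)O2 | target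

**Count and risks**

Total step count: 13. Longest linear sequence: 8 steps (steps 6 to 13, from 4-bromophenol); the ring A branch is 5 steps before the junction.

Steps most likely to fail:

1. Step 12 (proposed new method). What may go wrong: the lithium aldolate undergoes retro-aldol cleavage or E1cB loss of the C2 oxygen faster than it closes onto C8a, or the dilithio species loses Li2O by β-elimination before it is acylated; each erodes both yield and the C2 configuration. Fallback (known chemistry, ring C made at the flavone oxidation level): it sets out from bromide 17 and amide 12 and returns at 29. Bromine–lithium exchange on 17 (n-BuLi, −78 °C) and acylation with N-methoxy-N-methylacetamide would give the methyl ketone F1. Its lithium enolate (LiHMDS, THF) would be C-acylated by 12 in a Claisen-type condensation to the 1,3-diketone F2. The enolate oxygen of F2 would displace the C8a fluoride (K2CO3, DMF, 80 °C) to give the flavone F3. Enantioselective 1,4-reduction of F3 with a copper hydride made from Cu(OAc)2, the appropriate antipode of DTBM-SEGPHOS and (EtO)2MeSiH would give 29. No aldolate occurs on this path; the price is that C2 is set by catalyst control on the flavone.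

2. Step 13. What may go wrong: C-allylation of the electron-rich ring A by the π-allyl intermediate, opening of the oxirane by the freed neighbouring ring B phenol, or amine-promoted ring opening at C2 with loss of configuration. Fallback (isomerisation–hydrolysis in place of allyl transfer): it sets out from 29 and returns at 30. The three allyl ethers would be isomerised with [Ir(cod)(PMePh2)2]PF6 (activated with H2, THF, rt) to the tris[(E)-prop-1-enyl] ether F4. The enol ethers would then be hydrolysed with HgCl2/HgO in aqueous acetone at rt to give 30. Neither a π-allyl electrophile nor an amine is present on this path.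

3. Step 6. What may go wrong: O-alkylation and double alkylation compete with the wanted ortho-C-alkylation of the ambident phenoxide. Fallback (sigmatropic placement of the carbon chain): it sets out from 13 and returns at 14. O-Allylation (allyl bromide 11, K2CO3, acetone) would give allyl 4-bromophenyl ether F5. Aromatic Claisen rearrangement (N,N-diethylaniline, 200 °C) would give 2-allyl-4-bromophenol F6. Cross-metathesis with 2-methylbut-2-ene (second-generation Grubbs catalyst, RuCl2(=CHPh)(PCy3)(H2IMes), CH2Cl2, 40 °C) would give 14.

Further compounds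
F1 | step 12 | 1-{4-(allyloxy)-3-[((2R)-3,3-dimethyloxiran-2-yl)methyl]phenyl}ethan-1-one | CC(=O)c1ccc(OCC=C)c(C[C@H]2OC2(C)C)c1
F2 | step 12 | 1-[2,4-bis(allyloxy)-6-fluoro-3-prenylphenyl]-3-{4-(allyloxy)-3-[((2R)-3,3-dimethyloxiran-2-yl)methyl]phenyl}propane-1,3-dione | O=C(CC(=O)c1ccc(OCC=C)c(C[C@H]2OC2(C)C)c1)c1c(F)cc(OCC=C)c(CC=C(C)C)c1OCC=C
F3 | step 12 | 5,7-bis(allyloxy)-2-{4-(allyloxy)-3-[((2R)-3,3-dimethyloxiran-2-yl)methyl]phenyl}-6-prenyl-4H-chromen-4-one | CC(C)=CCc1c(OCC=C)cc2oc(-c3ccc(OCC=C)c(C[C@H]4OC4(C)C)c3)cc(=O)c2c1OCC=C
F4 | step 13 | (2S)-2-{3-[((2R)-3,3-dimethyloxiran-2-yl)methyl]-4-[(E)-prop-1-enyloxy]phenyl}-6-prenyl-5,7-bis[(E)-prop-1-enyloxy]chroman-4-one | CC(C)=CCc1c(O/C=C/C)cc2c(c1O/C=C/C)C(=O)C[C@@H](c1ccc(O/C=C/C)c(C[C@H]3OC3(C)C)c1)O2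
F5 | step 6 | 1-(allyloxy)-4-bromobenzene | C=CCOc1ccc(Br)cc1
F6 | step 6 | 2-allyl-4-bromophenol | C=CCc1cc(Br)ccc1O
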